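**Assumption:** the SMILES string is taken as the definition of the target, so ring B is read as the 7-hydroxy-2,3-dihydro-1-benzofuran-5-yl unit carried on C3 of ring A.

**Retrosynthetic overview**
1. The target ⇐ its deca-O-benzyl ether 38 ⇐ 1,3-dipolar cycloaddition of a symmetrical diaryl carbonyl ylide (thermal ring opening of trans-epoxide 36) with Z-stilbene 31; this closes the oxolane and sets its four stereocentres.
2. Z-stilbene 31 ⇐ aryl chloride 27 (rings A and B complete) by alkynylation and semi-hydrogenation.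
3. Each trans-2,3-diaryl-dihydrobenzofuran ⇐ aryl 1-methylallyl ether by aromatic Claisen rearrangement (sets C3 by 1,3-chirality transfer), alkene cleavage, aryl Grignard addition and acid ring closure (C3 sets C2).
4. The allyl ethers ⇐ Mitsunobu inversion of (S)- and (R)-but-3-yn-2-ol with two phenols, then hydrozirconation and cross-coupling.
5. Order of ring formation: ring B (steps 5–7), ring A (steps 11–13), oxolane (step 18).

Notation: Bn = benzyl. ArB = (2R,3R)-7-(benzyloxy)-2-[4-(benzyloxy)phenyl]-3-[3,5-bis(benzyloxy)phenyl]-2,3-dihydro-1-benzofuran-5-yl.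

**Route**

Step 1
Reactants: 1 2-(benzyloxy)phenol
Product: 2 2-(benzyloxy)-4-bromophenol
Conditions: NBS, MeCN, 0 °C
Reagents that add atoms: N-bromosuccinimide, O=C1CCC(=O)N1Br
Why: Electrophilic aromatic bromination goes para to the free hydroxyl group, the strongest director on the ring.

Step 2
Reactants: 2 2-(benzyloxy)-4-bromophenol; 3 (S)-but-3-yn-2-ol
Product: 4 2-(benzyloxy)-4-bromo-1-{[(2R)-but-3-yn-2-yl]oxy}benzene
Conditions: PPh3, DIAD, THF, 0 °C to rt
Reagents that add atoms: none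
Why: Mitsunobu etherification is an SN2 displacement at the activated propargylic carbinol, so the bought (S) centre is inverted cleanly to the (R) aryl ether.

Step 3
Reactants: 5 5-iodobenzene-1,3-diol
Product: 6 1,3-bis(benzyloxy)-5-iodobenzene
Conditions: BnBr (2.2 equiv), K2CO3, DMF, 60 °C
Reagents that add atoms: benzyl bromide, BrCc1ccccc1
Why: Williamson ether synthesis benzylates both phenoxides.

Step 4
Reactants: 4 (R)-aryl but-3-yn-2-yl ether; 6 1,3-bis(benzyloxy)-5-iodobenzene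
Product: 8 2-(benzyloxy)-1-{[(2R,3E)-4-[3,5-bis(benzyloxy)phenyl]but-3-en-2-yl]oxy}-4-bromobenzene, via alkenylzirconocene 7 (not isolated)
Conditions: Cp2Zr(H)Cl, THF, rt; then 6, Pd(PPh3)4 (5 mol%), rt
Reagents that add atoms: none
Why: Syn hydrozirconation of the terminal alkyne gives the (E)-alkenylzirconocene, which is transferred to the aryl iodide by palladium-catalysed cross-coupling (Negishi type) with retention of geometry while the aryl bromide and the ether stereocentre stay untouched.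

Step 5
Reactants: 8 (2R,3E)-allyl aryl ether
Product: 10 2-(benzyloxy)-6-{(1R,2E)-1-[3,5-bis(benzyloxy)phenyl]but-2-en-1-yl}-4-bromophenol, via ortho-dienone 9 (not isolated)
Conditions: PhNEt2, 180 °C
Reagents that add atoms: none
Why: Aromatic Claisen rearrangement, a [3,3]-sigmatropic shift through a chair transition state with the methyl group equatorial, delivers the allyl unit to the only free ortho carbon and transfers the (R) ether centre to the new benzylic carbon (R, the future C3 of ring B) before the dienone tautomerises to the phenol.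

Step 6
Reactants: 10 Claisen phenol of the ring B series
Product: 12 (3R)-7-(benzyloxy)-3-[3,5-bis(benzyloxy)phenyl]-5-bromo-2,3-dihydro-1-benzofuran-2-ol, via ozonide 11 (not isolated)
Conditions: O3 (titrated solution), CH2Cl2, −78 °C; then PPh3, −78 °C to rt; used crude
Reagents that add atoms: ozone, O=[O+][O-]
Why: Ozonolysis cleaves the only alkene and the diarylacetaldehyde is captured at once by the neighbouring phenol as a lactol, which keeps the benzylic stereocentre from enolising.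

Step 7
Reactants: 12 ring B lactol; 13 4-(benzyloxy)phenylmagnesium bromide
Product: 15 (2R,3R)-7-(benzyloxy)-2-[4-(benzyloxy)phenyl]-3-[3,5-bis(benzyloxy)phenyl]-5-bromo-2,3-dihydro-1-benzofuran, via diol 14 (not isolated)
Conditions: 13 (3 equiv), THF, −78 to −20 °C; aq NH4Cl; then TsOH·H2O (10 mol%), CH2Cl2, 0 °C
Reagents that add atoms: none
Why: Grignard addition to the ring-opened aldehyde gives a benzylic alcohol that ionises under acid to a 4-alkoxybenzyl cation, and the phenol oxygen closes the five-membered ring (dehydrative cycloetherification) anti to the C3 aryl group, so C3 sets C2 and both carbinol epimers converge on the 2,3-trans ring.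

Step 8
Reactants: 16 5-chlorobenzene-1,3-diol
Product: 17 3-(benzyloxy)-5-chlorophenol
Conditions: BnBr (1.0 equiv), K2CO3, DMF, rt
Reagents that add atoms: benzyl bromide, BrCc1ccccc1
Why: Williamson mono-benzylation of the symmetrical diol gives a statistical mixture from which the mono-ether is separated by chromatography.

Step 9
Reactants: 17 3-(benzyloxy)-5-chlorophenol; 18 (R)-but-3-yn-2-ol
Product: 19 1-(benzyloxy)-3-{[(2S)-but-3-yn-2-yl]oxy}-5-chlorobenzene
Conditions: PPh3, DIAD, THF, 0 °C to rt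
Reagents that add atoms: none
Why: Mitsunobu etherification inverts the bought (R) carbinol to the (S) aryl ether by SN2 displacement.

Step 10
Reactants: 19 (S)-aryl but-3-yn-2-yl ether; 15 ring B bromide
Product: 21 1-(benzyloxy)-3-chloro-5-{[(2S,3E)-4-ArB-but-3-en-2-yl]oxy}benzene, via alkenylzirconocene 20 (not isolated)
Conditions: Cp2Zr(H)Cl, THF, rt; then 15, Pd(PPh3)4 (5 mol%), ZnCl2 (20 mol%), THF, 50 °C
Reagents that add atoms: none
Why: Hydrozirconation followed by palladium-catalysed cross-coupling (Negishi type) joins the (E)-alkenyl group to the aryl bromide with retention of geometry, the aryl chloride being inert to Pd(PPh3)4 at this temperature.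

Step 11
Reactants: 21 (2S,3E)-allyl aryl ether carrying ArB
Product: 23 5-(benzyloxy)-3-chloro-2-[(1S,2E)-1-ArB-but-2-en-1-yl]phenol, via ortho-dienone 22 (not isolated)
Conditions: PhNEt2, 180 °C
Reagents that add atoms: none
Why: Aromatic Claisen rearrangement ([3,3]-sigmatropic, chair transition state) goes to the ortho carbon next to chlorine, which both meta substituents favour, and transfers the (S) ether centre to the new benzylic carbon (S, the future C3 of ring A).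

Step 12
Reactants: 23 Claisen phenol of the ring A series
Product: 25 (3S)-6-(benzyloxy)-4-chloro-3-ArB-2,3-dihydro-1-benzofuran-2-ol, via ozonide 24 (not isolated)
Conditions: O3 (titrated solution), CH2Cl2, −78 °C; then PPh3, −78 °C to rt; used crude
Reagents that add atoms: ozone, O=[O+][O-]
Why: Ozonolysis of the only alkene gives the aldehyde, which is stored as its lactol so that the diaryl-substituted stereocentre does not enolise.

Step 13
Reactants: 25 ring A lactol; 13 4-(benzyloxy)phenylmagnesium bromide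
Product: 27 (2S,3S)-6-(benzyloxy)-2-[4-(benzyloxy)phenyl]-4-chloro-3-ArB-2,3-dihydro-1-benzofuran, via diol 26 (not isolated)
Conditions: 13 (3 equiv), THF, −78 to −20 °C; aq NH4Cl; then TsOH·H2O (10 mol%), CH2Cl2, 0 °C
Reagents that add atoms: none
Why: Grignard addition and acid-mediated dehydrative cycloetherification through the 4-alkoxybenzyl cation close ring A with the new C2 aryl group trans to the C3 substituent, while ring B, already trans, is not changed by the acid.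

Step 14
Reactants: 28 3,5-bis(benzyloxy)benzaldehyde
Product: 29 1,3-bis(benzyloxy)-5-ethynylbenzene
Conditions: dimethyl (1-diazo-2-oxopropyl)phosphonate, K2CO3, MeOH/THF, rt
Reagents that add atoms: dimethyl (1-diazo-2-oxopropyl)phosphonate, CC(=O)C(=[N+]=[N-])P(=O)(OC)OC
Why: Seyferth–Gilbert homologation in the Ohira–Bestmann form converts the aldehyde into the terminal alkyne with one added carbon.

Step 15
Reactants: 27 aryl chloride with rings A and B; 29 1,3-bis(benzyloxy)-5-ethynylbenzene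
Product: 30 (2S,3S)-6-(benzyloxy)-2-[4-(benzyloxy)phenyl]-4-{[3,5-bis(benzyloxy)phenyl]ethynyl}-3-ArB-2,3-dihydro-1-benzofuran
Conditions: PdCl2(MeCN)2 (3 mol%), XPhos (9 mol%), Cs2CO3, 1,4-dioxane, 90 °C
Reagents that add atoms: none
Why: Copper-free Sonogashira coupling with a bulky electron-rich biarylphosphine lets palladium insert into the hindered aryl chloride without touching any stereocentre.

Step 16
Reactants: 30 diarylalkyne
Product: 31 (2S,3S)-6-(benzyloxy)-2-[4-(benzyloxy)phenyl]-4-{(Z)-2-[3,5-bis(benzyloxy)phenyl]ethenyl}-3-ArB-2,3-dihydro-1-benzofuran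
Conditions: H2 (1 atm), Pd/CaCO3 poisoned with Pb(OAc)2, quinoline, EtOAc, rt
Reagents that add atoms: none
Why: Lindlar semi-hydrogenation adds hydrogen syn to the alkyne and stops at the Z-alkene, leaving the benzyl ethers intact.

Step 17
Reactants: 32 4-(benzyloxy)benzaldehyde; 33 4-(benzyloxy)benzyl chloride
Product: 36 trans-2,3-bis[4-(benzyloxy)phenyl]oxirane (racemic), via sulfonium chloride 34 (not isolated), via sulfonium ylide 35 (not isolated)
Conditions: tetrahydrothiophene (1.2 equiv), powdered KOH, MeCN, rt; purified on basic alumina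
Reagents that add atoms: none
Why: Corey–Chaykovsky-type epoxidation by the benzyl sulfonium ylide formed in the flask gives the trans-epoxide through reversible betaine formation, and the racemate suffices because the epoxide only serves as the source of an achiral ylide.

Step 18
Reactants: 31 Z-stilbene; 36 trans-2,3-bis[4-(benzyloxy)phenyl]oxirane
Product: 38 deca-O-benzyl derivative of the target, via carbonyl ylide 37 (not isolated)
Conditions: 36 (3 equiv), K2CO3 (solid), 1,2-dichlorobenzene, 180 °C, sealed tube, dark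
Reagents that add atoms: none
Why: Thermal conrotatory electrocyclic opening of the trans-epoxide gives the exo,exo carbonyl ylide, which adds to the alkene in a concerted suprafacial 1,3-dipolar cycloaddition: the ylide shape sets the 2,5-cis aryl groups, the Z-alkene sets the 3,4-cis aryl groups, the exo approach places them trans to the C2 and C5 aryl groups, and the ylide should prefer the alkene face turned away from the C3 substituent of ring A, which on a simple conformational model gives the (2R,3S,4R,5S) oxolane.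

Step 19
Reactants: 38 deca-O-benzyl derivative of the target
Product: 39 target
Conditions: H2 (1 atm), Pd on carbon (10%), THF/MeOH, rt, stopped at full debenzylation
Reagents that add atoms: none
Why: Catalytic hydrogenolysis cleaves the ten aryl benzyl ethers faster than the cyclic benzylic C–O bonds of the two dihydrobenzofurans and the oxolane, and no stereocentre is touched.

**Compound list**
1 | 2-(benzyloxy)phenol | Oc1ccccc1OCc1ccccc1 | starting material
2 | 2-(benzyloxy)-4-bromophenol | Oc1ccc(Br)cc1OCc1ccccc1 | intermediate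
3 | (S)-but-3-yn-2-ol | C[C@H](O)C#C | starting material
4 | 2-(benzyloxy)-4-bromo-1-{[(2R)-but-3-yn-2-yl]oxy}benzene | C[C@@H](Oc1ccc(Br)cc1OCc1ccccc1)C#C | intermediate
5 | 5-iodobenzene-1,3-diol | Oc1cc(O)cc(I)c1 | starting material
6 | 1,3-bis(benzyloxy)-5-iodobenzene | Ic1cc(OCc2ccccc2)cc(OCc2ccccc2)c1 | intermediate
7 | chlorobis(cyclopentadienyl){(1E,3R)-3-[2-(benzyloxy)-4-bromophenoxy]but-1-en-1-yl}zirconium | C[C@@H](Oc1ccc(Br)cc1OCc1ccccc1)/C=C/[Zr](Cl)(C1C=CC=C1)C1C=CC=C1 | intermediate (not isolated)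
8 | 2-(benzyloxy)-1-{[(2R,3E)-4-[3,5-bis(benzyloxy)phenyl]but-3-en-2-yl]oxy}-4-bromobenzene | C[C@@H](Oc1ccc(Br)cc1OCc1ccccc1)/C=C/c1cc(OCc2ccccc2)cc(OCc2ccccc2)c1 | intermediate
9 | (6S)-2-(benzyloxy)-6-{(1S,2E)-1-[3,5-bis(benzyloxy)phenyl]but-2-en-1-yl}-4-bromocyclohexa-2,4-dien-1-one | O=C1C(OCc2ccccc2)=CC(Br)=C[C@@H]1[C@@H](c1cc(OCc2ccccc2)cc(OCc2ccccc2)c1)/C=C/C | intermediate (not isolated)
10 | 2-(benzyloxy)-6-{(1R,2E)-1-[3,5-bis(benzyloxy)phenyl]but-2-en-1-yl}-4-bromophenol | C/C=C/[C@H](c1cc(OCc2ccccc2)cc(OCc2ccccc2)c1)c1cc(Br)cc(OCc2ccccc2)c1O | intermediate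
11 | 2-(benzyloxy)-6-{(R)-[3,5-bis(benzyloxy)phenyl](5-methyl-1,2,4-trioxolan-3-yl)methyl}-4-bromophenol (trioxolane epimers) | CC1OOC(O1)[C@H](c1cc(OCc2ccccc2)cc(OCc2ccccc2)c1)c1cc(Br)cc(OCc2ccccc2)c1O | intermediate (not isolated)
12 | (3R)-7-(benzyloxy)-3-[3,5-bis(benzyloxy)phenyl]-5-bromo-2,3-dihydro-1-benzofuran-2-ol (both C2 epimers) | OC1Oc2c(OCc3ccccc3)cc(Br)cc2[C@H]1c1cc(OCc2ccccc2)cc(OCc2ccccc2)c1 | intermediate
13 | 4-(benzyloxy)phenylmagnesium bromide | Br[Mg]c1ccc(OCc2ccccc2)cc1 | starting material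
14 | 2-(benzyloxy)-6-{(1R)-2-[4-(benzyloxy)phenyl]-1-[3,5-bis(benzyloxy)phenyl]-2-hydroxyethyl}-4-bromophenol (both carbinol epimers) | OC(c1ccc(OCc2ccccc2)cc1)[C@H](c1cc(OCc2ccccc2)cc(OCc2ccccc2)c1)c1cc(Br)cc(OCc2ccccc2)c1O | intermediate (not isolated)
15 | (2R,3R)-7-(benzyloxy)-2-[4-(benzyloxy)phenyl]-3-[3,5-bis(benzyloxy)phenyl]-5-bromo-2,3-dihydro-1-benzofuran | Brc1cc(OCc2ccccc2)c2c(c1)[C@@H](c1cc(OCc3ccccc3)cc(OCc3ccccc3)c1)[C@H](c1ccc(OCc3ccccc3)cc1)O2 | intermediate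
16 | 5-chlorobenzene-1,3-diol | Oc1cc(O)cc(Cl)c1 | starting material
17 | 3-(benzyloxy)-5-chlorophenol | Oc1cc(Cl)cc(OCc2ccccc2)c1 | intermediate
18 | (R)-but-3-yn-2-ol | C[C@@H](O)C#C | starting material
19 | 1-(benzyloxy)-3-{[(2S)-but-3-yn-2-yl]oxy}-5-chlorobenzene | C[C@H](Oc1cc(Cl)cc(OCc2ccccc2)c1)C#C | intermediate
20 | chlorobis(cyclopentadienyl){(1E,3S)-3-[3-(benzyloxy)-5-chlorophenoxy]but-1-en-1-yl}zirconium | C[C@H](Oc1cc(Cl)cc(OCc2ccccc2)c1)/C=C/[Zr](Cl)(C1C=CC=C1)C1C=CC=C1 | intermediate (not isolated)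
21 | 1-(benzyloxy)-3-chloro-5-{[(2S,3E)-4-ArB-but-3-en-2-yl]oxy}benzene | C[C@H](Oc1cc(Cl)cc(OCc2ccccc2)c1)/C=C/c1cc(OCc2ccccc2)c2c(c1)[C@@H](c1cc(OCc3ccccc3)cc(OCc3ccccc3)c1)[C@H](c1ccc(OCc3ccccc3)cc1)O2 | intermediate
22 | (6S)-3-(benzyloxy)-5-chloro-6-[(1R,2E)-1-ArB-but-2-en-1-yl]cyclohexa-2,4-dien-1-one | O=C1C=C(OCc2ccccc2)C=C(Cl)[C@H]1[C@H](c1cc(OCc2ccccc2)c2c(c1)[C@@H](c1cc(OCc3ccccc3)cc(OCc3ccccc3)c1)[C@H](c1ccc(OCc3ccccc3)cc1)O2)/C=C/C | intermediate (not isolated)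
23 | 5-(benzyloxy)-3-chloro-2-[(1S,2E)-1-ArB-but-2-en-1-yl]phenol | C/C=C/[C@@H](c1cc(OCc2ccccc2)c2c(c1)[C@@H](c1cc(OCc3ccccc3)cc(OCc3ccccc3)c1)[C@H](c1ccc(OCc3ccccc3)cc1)O2)c1c(Cl)cc(OCc2ccccc2)cc1O | intermediate
24 | 5-(benzyloxy)-3-chloro-2-[(S)-ArB(5-methyl-1,2,4-trioxolan-3-yl)methyl]phenol (trioxolane epimers) | CC1OOC(O1)[C@@H](c1cc(OCc2ccccc2)c2c(c1)[C@@H](c1cc(OCc3ccccc3)cc(OCc3ccccc3)c1)[C@H](c1ccc(OCc3ccccc3)cc1)O2)c1c(Cl)cc(OCc2ccccc2)cc1O | intermediate (not isolated)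
25 | (3S)-6-(benzyloxy)-4-chloro-3-ArB-2,3-dihydro-1-benzofuran-2-ol (both C2 epimers) | OC1Oc2cc(OCc3ccccc3)cc(Cl)c2[C@@H]1c1cc(OCc2ccccc2)c2c(c1)[C@@H](c1cc(OCc3ccccc3)cc(OCc3ccccc3)c1)[C@H](c1ccc(OCc3ccccc3)cc1)O2 | intermediate
26 | 5-(benzyloxy)-2-{(1S)-2-[4-(benzyloxy)phenyl]-1-ArB-2-hydroxyethyl}-3-chlorophenol (both carbinol epimers) | OC(c1ccc(OCc2ccccc2)cc1)[C@@H](c1cc(OCc2ccccc2)c2c(c1)[C@@H](c1cc(OCc3ccccc3)cc(OCc3ccccc3)c1)[C@H](c1ccc(OCc3ccccc3)cc1)O2)c1c(Cl)cc(OCc2ccccc2)cc1O | intermediate (not isolated)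
27 | (2S,3S)-6-(benzyloxy)-2-[4-(benzyloxy)phenyl]-4-chloro-3-ArB-2,3-dihydro-1-benzofuran | c6ccccc6COc1ccc([C@H]2Oc3cc(OCc6ccccc6)cc(Cl)c3[C@@H]2c2cc(OCc6ccccc6)c3c(c2)[C@@H](c2cc(OCc6ccccc6)cc(OCc6ccccc6)c2)[C@H](c2ccc(OCc6ccccc6)cc2)O3)cc1 | intermediate
28 | 3,5-bis(benzyloxy)benzaldehyde | O=Cc1cc(OCc2ccccc2)cc(OCc2ccccc2)c1 | starting material
29 | 1,3-bis(benzyloxy)-5-ethynylbenzene | C#Cc1cc(OCc2ccccc2)cc(OCc2ccccc2)c1 | intermediate
30 | (2S,3S)-6-(benzyloxy)-2-[4-(benzyloxy)phenyl]-4-{[3,5-bis(benzyloxy)phenyl]ethynyl}-3-ArB-2,3-dihydro-1-benzofuran | c6ccccc6COc1ccc([C@H]2Oc3cc(OCc6ccccc6)cc(C#Cc4cc(OCc6ccccc6)cc(OCc6ccccc6)c4)c3[C@@H]2c2cc(OCc6ccccc6)c3c(c2)[C@@H](c2cc(OCc6ccccc6)cc(OCc6ccccc6)c2)[C@H](c2ccc(OCc6ccccc6)cc2)O3)cc1 | intermediate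
31 | (2S,3S)-6-(benzyloxy)-2-[4-(benzyloxy)phenyl]-4-{(Z)-2-[3,5-bis(benzyloxy)phenyl]ethenyl}-3-ArB-2,3-dihydro-1-benzofuran | c6ccccc6COc1ccc([C@H]2Oc3cc(OCc6ccccc6)cc(/C=C\c4cc(OCc6ccccc6)cc(OCc6ccccc6)c4)c3[C@@H]2c2cc(OCc6ccccc6)c3c(c2)[C@@H](c2cc(OCc6ccccc6)cc(OCc6ccccc6)c2)[C@H](c2ccc(OCc6ccccc6)cc2)O3)cc1 | intermediate
32 | 4-(benzyloxy)benzaldehyde | O=Cc1ccc(OCc2ccccc2)cc1 | starting material
33 | 4-(benzyloxy)benzyl chloride | ClCc1ccc(OCc2ccccc2)cc1 | starting material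
34 | 1-[4-(benzyloxy)benzyl]tetrahydrothiophenium chloride | [Cl-].c1ccccc1COc1ccc(C[S+]2CCCC2)cc1 | intermediate (not isolated)
35 | [4-(benzyloxy)phenyl](tetrahydrothiophenium-1-yl)methanide | c1ccccc1COc1ccc([CH-][S+]2CCCC2)cc1 | intermediate (not isolated)
36 | trans-2,3-bis[4-(benzyloxy)phenyl]oxirane, racemic (SMILES shows the (2S,3S) enantiomer) | c1ccccc1COc1ccc([C@@H]2O[C@H]2c2ccc(OCc3ccccc3)cc2)cc1 | intermediate
37 | exo,exo-1,3-bis[4-(benzyloxy)phenyl] carbonyl ylide (planar, W-shaped) | c1ccccc1COc1ccc(C=[O+][CH-]c2ccc(OCc3ccccc3)cc2)cc1 | intermediate (not isolated)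
38 | (2S,3S)-6-(benzyloxy)-2-[4-(benzyloxy)phenyl]-4-{(2R,3S,4R,5S)-2,5-bis[4-(benzyloxy)phenyl]-4-[3,5-bis(benzyloxy)phenyl]oxolan-3-yl}-3-ArB-2,3-dihydro-1-benzofuran | c6ccccc6COc1ccc([C@H]2Oc3cc(OCc6ccccc6)cc([C@@H]4[C@H](c5cc(OCc6ccccc6)cc(OCc6ccccc6)c5)[C@@H](c5ccc(OCc6ccccc6)cc5)O[C@H]4c4ccc(OCc6ccccc6)cc4)c3[C@@H]2c2cc(OCc6ccccc6)c3c(c2)[C@@H](c2cc(OCc6ccccc6)cc(OCc6ccccc6)c2)[C@H](c2ccc(OCc6ccccc6)cc2)O3)cc1 | intermediate
39 | target | Oc1ccc([C@H]2Oc3cc(O)cc([C@@H]4[C@H](c5cc(O)cc(O)c5)[C@@H](c5ccc(O)cc5)O[C@H]4c4ccc(O)cc4)c3[C@@H]2c2cc(O)c3c(c2)[C@@H](c2cc(O)cc(O)c2)[C@H](c2ccc(O)cc2)O3)cc1 | target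

**Step count**
Total: 19 steps. Longest linear sequence: 14 steps (1, 2, 4, 5, 6, 7, 10, 11, 12, 13, 15, 16, 18, 19).

**Three steps most likely to fail, with fallbacks**

Step 18 (carbonyl ylide cycloaddition). The ylide is electron-rich and the Z-stilbene is hindered and unactivated, so the addition may be slow against epoxide rearrangement, and the face selectivity rests on substrate control that is predicted, not proven. The all-inverted oxolane isomer would have to be removed by chromatography. If no useful adduct forms, the oxolane can be closed by oxidative 8–8′ coupling of two 4-hydroxystilbenes with capture of water, at the price of isomer separation. This branch sets out from chloride 27 and iodide 6. Suzuki–Miyaura coupling of each with commercial (E)-2-(4-hydroxyphenyl)ethenylboronic acid pinacol ester (Pd(OAc)2, SPhos, K3PO4, dioxane/H2O for 27; Pd(PPh3)4, K2CO3 for 6) gives the ring A (E)-4-hydroxystilbene F1 and 3,5-di-O-benzylresveratrol F2. Oxidising the two phenols together with Ag2O in wet acetone joins their β-carbons to the bis(quinone methide) F3. Water adds to one quinone methide and the new alcohol closes on the other to give the octa-O-benzyl derivative of the target, F4, which is separated from homodimers and oxolane stereoisomers by HPLC. Hydrogenolysis as in step 19 then comes back to the route at 39.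

Step 13 (Grignard addition to the lactol, and equally step 7). The open aldehyde has a doubly benzylic α-hydrogen, so enolisation by the Grignard reagent lowers the yield and acid can dehydrate the lactol to an achiral 3-arylbenzofuran. The fallback sets out from phenol 23. Silylation (t-BuMe2SiCl, imidazole, DMF) gives silyl ether F5. Ozonolysis (O3, then PPh3) gives, through ozonide F6, the discrete aldehyde F7. This is added cold to the organocerium reagent made from 13 and CeCl3 (THF, −78 °C) to give carbinol F8. Bu4NF and then TsOH·H2O free the phenol (diol 26) and close the ring, coming back at 27.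

Step 15 (Sonogashira coupling of the aryl chloride). The chloride is electron-rich and sits next to the crowded C3 substituent, so oxidative addition or alkyne transfer may stall. The fallback sets out from chloride 27. Miyaura borylation (B2pin2, PdCl2(MeCN)2, XPhos, KOAc, dioxane, 100 °C) gives arylboronate F9. Aldehyde 28 is converted by Stork–Zhao olefination (Ph3P(CH2I)I, NaN(SiMe3)2, THF, −78 °C) into (Z)-vinyl iodide F10. Stereoretentive Suzuki–Miyaura coupling of F9 with F10 (PdCl2(dppf), Cs2CO3, THF/H2O, rt) gives Z-stilbene 31 directly, so the route is rejoined at 31 without alkyne 30 or the semi-hydrogenation.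

**Further compounds**
F1 | step 18 | (2S,3S)-6-(benzyloxy)-2-[4-(benzyloxy)phenyl]-4-[(E)-2-(4-hydroxyphenyl)ethenyl]-3-ArB-2,3-dihydro-1-benzofuran | c6ccccc6COc1ccc([C@H]2Oc3cc(OCc6ccccc6)cc(/C=C/c4ccc(O)cc4)c3[C@@H]2c2cc(OCc6ccccc6)c3c(c2)[C@@H](c2cc(OCc6ccccc6)cc(OCc6ccccc6)c2)[C@H](c2ccc(OCc6ccccc6)cc2)O3)cc1
F2 | step 18 | 4-{(E)-2-[3,5-bis(benzyloxy)phenyl]ethenyl}phenol (3,5-di-O-benzylresveratrol) | Oc1ccc(/C=C/c2cc(OCc3ccccc3)cc(OCc3ccccc3)c2)cc1
F3 | step 18 | 8–8′-coupled bis(quinone methide) of F1 and F2, shown with the configuration that leads to the target | c6ccccc6COc1ccc([C@H]2Oc3cc(OCc6ccccc6)cc([C@@H](C=C4C=CC(=O)C=C4)[C@H](c5cc(OCc6ccccc6)cc(OCc6ccccc6)c5)C=C4C=CC(=O)C=C4)c3[C@@H]2c2cc(OCc6ccccc6)c3c(c2)[C@@H](c2cc(OCc6ccccc6)cc(OCc6ccccc6)c2)[C@H](c2ccc(OCc6ccccc6)cc2)O3)cc1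
F4 | step 18 | octa-O-benzyl derivative of the target (free hydroxyl on both oxolane 4-hydroxyphenyl groups) | c6ccccc6COc1ccc([C@H]2Oc3cc(OCc6ccccc6)cc([C@@H]4[C@H](c5cc(OCc6ccccc6)cc(OCc6ccccc6)c5)[C@@H](c5ccc(O)cc5)O[C@H]4c4ccc(O)cc4)c3[C@@H]2c2cc(OCc6ccccc6)c3c(c2)[C@@H](c2cc(OCc6ccccc6)cc(OCc6ccccc6)c2)[C@H](c2ccc(OCc6ccccc6)cc2)O3)cc1
F5 | step 13 | tert-butyldimethylsilyl ether of phenol 23 | C/C=C/[C@@H](c1cc(OCc2ccccc2)c2c(c1)[C@@H](c1cc(OCc3ccccc3)cc(OCc3ccccc3)c1)[C@H](c1ccc(OCc3ccccc3)cc1)O2)c1c(Cl)cc(OCc2ccccc2)cc1O[Si](C)(C)C(C)(C)C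
F6 | step 13 | ozonide (5-methyl-1,2,4-trioxolan-3-yl compound) of F5 | CC1OOC(O1)[C@@H](c1cc(OCc2ccccc2)c2c(c1)[C@@H](c1cc(OCc3ccccc3)cc(OCc3ccccc3)c1)[C@H](c1ccc(OCc3ccccc3)cc1)O2)c1c(Cl)cc(OCc2ccccc2)cc1O[Si](C)(C)C(C)(C)C
F7 | step 13 | (2S)-2-ArB-2-[4-(benzyloxy)-2-(tert-butyldimethylsilyloxy)-6-chlorophenyl]acetaldehyde | O=C[C@@H](c1cc(OCc2ccccc2)c2c(c1)[C@@H](c1cc(OCc3ccccc3)cc(OCc3ccccc3)c1)[C@H](c1ccc(OCc3ccccc3)cc1)O2)c1c(Cl)cc(OCc2ccccc2)cc1O[Si](C)(C)C(C)(C)C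
F8 | step 13 | (2S)-2-ArB-1-[4-(benzyloxy)phenyl]-2-[4-(benzyloxy)-2-(tert-butyldimethylsilyloxy)-6-chlorophenyl]ethan-1-ol (both carbinol epimers) | OC(c1ccc(OCc2ccccc2)cc1)[C@@H](c1cc(OCc2ccccc2)c2c(c1)[C@@H](c1cc(OCc3ccccc3)cc(OCc3ccccc3)c1)[C@H](c1ccc(OCc3ccccc3)cc1)O2)c1c(Cl)cc(OCc2ccccc2)cc1O[Si](C)(C)C(C)(C)C
F9 | step 15 | (2S,3S)-6-(benzyloxy)-2-[4-(benzyloxy)phenyl]-3-ArB-4-(4,4,5,5-tetramethyl-1,3,2-dioxaborolan-2-yl)-2,3-dihydro-1-benzofuran | c6ccccc6COc1ccc([C@H]2Oc3cc(OCc6ccccc6)cc(B4OC(C)(C)C(C)(C)O4)c3[C@@H]2c2cc(OCc6ccccc6)c3c(c2)[C@@H](c2cc(OCc6ccccc6)cc(OCc6ccccc6)c2)[C@H](c2ccc(OCc6ccccc6)cc2)O3)cc1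
F10 | step 15 | 1,3-bis(benzyloxy)-5-[(Z)-2-iodoethenyl]benzene | I/C=C\c1cc(OCc2ccccc2)cc(OCc2ccccc2)c1
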